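**Plan**
Cuts, in retrosynthetic order: (a) the C5–CHO bond; (b) the O1–C2 bond of the dihydropyran ring (with the C3–H bond), which opens the chroman to an achiral ortho-geranylgeranyl hydroquinone; (c) the aryl–C1' bond, giving a brominated hydroquinone dimethyl ether and geranylgeranyl bromide.
Forward: the benzene ring is bought, the C20 chain is joined by arylcopper allylation, the hydroquinone is unmasked by way of the quinone, the dihydropyran ring is closed last by a tocopherol cyclase (a proton-initiated prenylquinol cycloisomerase), and the formyl group is put on at the end.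
Enabling feature: in the quinol the hydroxyl on ring carbon C1 (future C8a–O1) is ortho to the allylic chain on C6 (future C4a), so O1 and the tertiary carbon C3' of the (E)-C2'=C3' alkene (future C2) can close the six-membered ring O1–C2–C3–C4–C4a–C8a; the para hydroxyl (future O6) and the ring methyl (future 8-CH3) complete the native substrate pattern of the enzyme.
Stereochemistry: the single stereocentre C2 (R) is created in the enzymatic ring closure by the chiral active site; the (3'E,7'E) alkenes come unchanged from (2E,6E,10E)-geranylgeraniol.

Key step: step 7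

Remark: the target is read as (2R)-5-formyl-δ-tocotrienol with a (3'E,7'E) side chain; 4-methoxy-2-methylphenol and (2E,6E,10E)-geranylgeraniol are taken as purchasable, and the cyclase is used as a recombinant protein catalyst.

**Step 1**
Reactants: 1 4-methoxy-2-methylphenol
Product: 2 2-bromo-4-methoxy-6-methylphenol
Conditions: NBS (1.0 equiv), i-Pr2NH (cat.), CH2Cl2, 0 °C
Reagents that add atoms: N-bromosuccinimide, O=C1CCC(=O)N1Br
Why: Electrophilic aromatic bromination, in which the free hydroxyl is the strongest donor and its para position is blocked by the methoxy group, so the single open ortho position C6 should be brominated.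

**Step 2**
Reactants: 2 2-bromo-4-methoxy-6-methylphenol
Product: 3 1-bromo-2,5-dimethoxy-3-methylbenzene
Conditions: MeI, K2CO3, DMF, rt
Reagents that add atoms: iodomethane, CI
Why: Williamson ether synthesis, which masks the acidic hydroxyl before the aryl metal is made and leaves both oxygens in a form that one oxidant removes together later.

**Step 3**
Reactants: 4 (2E,6E,10E)-geranylgeraniol
Product: 5 (2E,6E,10E)-geranylgeranyl bromide
Conditions: PBr3 (0.4 equiv), Et2O, −10 → 0 °C, dark; used crude
Reagents that add atoms: phosphorus tribromide, BrP(Br)Br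
Why: Conversion of a primary allylic alcohol into the bromide by activation with PBr3 and SN2 displacement, which at low temperature in ether should keep the (2E) geometry and avoid allylic transposition.

**Step 4**
Reactants: 3 1-bromo-2,5-dimethoxy-3-methylbenzene; 5 (2E,6E,10E)-geranylgeranyl bromide
Product: 8 2,5-dimethoxy-1-methyl-3-geranylgeranylbenzene, via aryllithium 6 (not isolated), via arylcopper 7 (not isolated)
Conditions: n-BuLi, THF, −78 °C; CuBr·SMe2 (1.05 equiv), −78 → −40 °C; then 5, −78 → 0 °C
Reagents that add atoms: none
Why: Bromine–lithium exchange, transmetalation to an arylcopper of monovalent copper and copper-mediated allylic substitution, in which the aryl group goes to the unhindered primary α-carbon of 5 (SN2, not SN2'), so the chain is joined with all its (E)-alkenes unchanged.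

**Step 5**
Reactants: 8 2,5-dimethoxy-1-methyl-3-geranylgeranylbenzene
Product: 9 2-methyl-6-geranylgeranyl-1,4-benzoquinone
Conditions: (NH4)2Ce(NO3)6 (2.5 equiv), MeCN/CH2Cl2/H2O, 0 °C, short reaction time
Reagents that add atoms: water, O
Why: Oxidative demethylation of a hydroquinone dimethyl ether by tetravalent cerium, in which one-electron oxidation of the electron-rich arene and ipso attack of water expel two molecules of methanol, while the isolated trisubstituted alkenes are harder to oxidise than the dialkoxyarene and should survive at 0 °C.

**Step 6**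
Reactants: 9 2-methyl-6-geranylgeranyl-1,4-benzoquinone
Product: 10 2-methyl-6-geranylgeranylbenzene-1,4-diol
Conditions: Na2S2O4, Et2O/H2O, rt, argon; used at once
Reagents that add atoms: none
Why: Two-electron reduction of a para-benzoquinone to the hydroquinone by dithionite in a two-phase system, a reagent that leaves isolated alkenes alone.

**Step 7**
Reactants: 10 2-methyl-6-geranylgeranylbenzene-1,4-diol
Product: 11 (R)-δ-tocotrienol
Conditions: tocopherol cyclase (recombinant, VTE1 type, EC 5.5.1.24, as lysate of an E. coli expression strain), KH2PO4/K2HPO4 buffer pH 7.3, sodium L-ascorbate (NaC6H7O6), 2-hydroxypropyl-β-cyclodextrin, N2, dark, 30 °C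
Reagents that add atoms: none
Why: The enzyme binds the quinol by its para hydroxyl and lipophilic chain, an active-site acid protonates C2' of the proximal (E)-C2'=C3' alkene, and the hydroxyl oxygen on C1 adds to the developing tertiary cation at C3', so the step is a cycloisomerisation without by-product. The closest known reaction type is the native reaction of tocopherol cyclases on 2-methyl-6-phytyl- and 2-methyl-6-geranylgeranyl-1,4-benzoquinols, the enzymatic counterpart of the acid-catalysed hydroalkoxylation of ortho-prenylphenols to chromans. The dihydropyran ring closes in the 6-endo-trig mode, O1 bonding to C3' with both alkene carbons inside the new ring. The new stereocentre C2 is controlled by the chiral active site alone, since the substrate is achiral; the enzyme exposes one face of the alkene to proton and oxygen and should give the (R)-chroman common to natural tocochromanols. The step needs reaction of only the proximal of four trisubstituted alkenes and no cation–olefin cyclisation along the chain; this is secured because the medium is neutral and only the C2'=C3' alkene lies within reach of the bound ortho hydroxyl, while the para hydroxyl cannot reach the chain.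

**Step 8**
Reactants: 11 (R)-δ-tocotrienol
Product: 13 (R)-5-formyl-δ-tocotrienol (the target), via 5-hydroxymethyl-δ-tocotrienol 12 (not isolated)
Conditions: MgCl2 (anhydrous), Et3N, (CH2O)n, THF, reflux, argon
Reagents that add atoms: paraformaldehyde (reacting as formaldehyde), C=O
Why: Magnesium-mediated ortho-formylation of a phenol (Casnati–Skattebøl reaction), in which the magnesium phenoxide delivers formaldehyde to an ortho carbon through a six-membered chelate and the salicyl alkoxide is oxidised by a second formaldehyde through hydride transfer; attack is expected at C5 and not C7 because the fused dihydropyran ring localises the aromatic bonds (Mills–Nixon effect) and makes C5 the more nucleophilic ortho position of 8-methylchroman-6-ols, while the non-acidic medium spares the three alkenes and the stereocentre.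

**Compound list**
1 | 4-methoxy-2-methylphenol | COc1ccc(O)c(C)c1 | starting material
2 | 2-bromo-4-methoxy-6-methylphenol | COc1cc(C)c(O)c(Br)c1 | intermediate
3 | 1-bromo-2,5-dimethoxy-3-methylbenzene | COc1cc(C)c(OC)c(Br)c1 | intermediate
4 | (2E,6E,10E)-3,7,11,15-tetramethylhexadeca-2,6,10,14-tetraen-1-ol (geranylgeraniol) | CC(C)=CCC/C(C)=C/CC/C(C)=C/CC/C(C)=C/CO | starting material
5 | (2E,6E,10E)-1-bromo-3,7,11,15-tetramethylhexadeca-2,6,10,14-tetraene (geranylgeranyl bromide) | CC(C)=CCC/C(C)=C/CC/C(C)=C/CC/C(C)=C/CBr | intermediate
6 | (2,5-dimethoxy-3-methylphenyl)lithium (formed in the flask) | [Li]c1cc(OC)cc(C)c1OC | intermediate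
7 | (2,5-dimethoxy-3-methylphenyl)copper (formed in the flask) | [Cu]c1cc(OC)cc(C)c1OC | intermediate
8 | 2,5-dimethoxy-1-methyl-3-[(2E,6E,10E)-3,7,11,15-tetramethylhexadeca-2,6,10,14-tetraen-1-yl]benzene | CC(C)=CCC/C(C)=C/CC/C(C)=C/CC/C(C)=C/Cc1cc(OC)cc(C)c1OC | intermediate
9 | 2-methyl-6-[(2E,6E,10E)-3,7,11,15-tetramethylhexadeca-2,6,10,14-tetraen-1-yl]cyclohexa-2,5-diene-1,4-dione | CC(C)=CCC/C(C)=C/CC/C(C)=C/CC/C(C)=C/CC1=CC(=O)C=C(C)C1=O | intermediate
10 | 2-methyl-6-[(2E,6E,10E)-3,7,11,15-tetramethylhexadeca-2,6,10,14-tetraen-1-yl]benzene-1,4-diol | CC(C)=CCC/C(C)=C/CC/C(C)=C/CC/C(C)=C/Cc1cc(O)cc(C)c1O | intermediate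
11 | (2R)-2,8-dimethyl-2-[(3E,7E)-4,8,12-trimethyltrideca-3,7,11-trien-1-yl]-3,4-dihydro-2H-chromen-6-ol ((R)-δ-tocotrienol) | CC(C)=CCC/C(C)=C/CC/C(C)=C/CC[C@]1(C)CCc2cc(O)cc(C)c2O1 | intermediate
12 | (2R)-5-(hydroxymethyl)-2,8-dimethyl-2-[(3E,7E)-4,8,12-trimethyltrideca-3,7,11-trien-1-yl]-3,4-dihydro-2H-chromen-6-ol (formed in the flask) | CC(C)=CCC/C(C)=C/CC/C(C)=C/CC[C@]1(C)CCc2c(CO)c(O)cc(C)c2O1 | intermediate
13 | (2R)-6-hydroxy-2,8-dimethyl-2-[(3E,7E)-4,8,12-trimethyltrideca-3,7,11-trien-1-yl]-3,4-dihydro-2H-chromene-5-carbaldehyde | CC(C)=CCC/C(C)=C/CC/C(C)=C/CC[C@]1(C)CCc2c(C=O)c(O)cc(C)c2O1 | target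

**Count**
Total steps: 8. Longest linear sequence: 7 steps (1 → 2 → 3 → 8 → 9 → 10 → 11 → 13; steps 1, 2, 4, 5, 6, 7, 8).

**Steps most likely to fail**

Step 7. The membrane-associated cyclase may turn over too slowly with a water-insoluble substrate on a preparative scale, and the quinol may autoxidise back to the quinone, which the enzyme does not accept. The fallback is a chemical ring closure without asymmetric induction followed by separation of enantiomers. It sets out from quinone 9. Heating in pyridine should tautomerise it to the ortho-quinone methide, which closes by oxa-6π electrocyclisation to racemic 2,8-dimethyl-2-[(3E,7E)-4,8,12-trimethyltrideca-3,7,11-trien-1-yl]-2H-chromen-6-ol F1. Reduction of the styrene-type C3=C4 bond with sodium in boiling ethanol, which leaves isolated alkenes alone, should give racemic δ-tocotrienol F2. Preparative chromatography on a cellulose tris(3,5-dimethylphenylcarbamate) phase would remove (S)-δ-tocotrienol F3, and the route is rejoined at 11.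

Step 8. The chelate-directed delivery of formaldehyde may discriminate poorly between C5 and C7, the two ortho positions of the 6-hydroxyl, or run on to methoxymethyl ethers. The fallback separates site selection from carbon introduction. It sets out from 11. NBS (1.0 equiv) with catalytic i-Pr2NH in CH2Cl2 at −78 °C should brominate the more reactive C5 position to give (R)-5-bromo-δ-tocotrienol F4, from which any C7 isomer can be removed. n-BuLi (2.2 equiv) in THF at −78 °C then lithiates the oxygen and exchanges the bromine, and the dianion is quenched with DMF and aqueous NH4Cl to rejoin the route at 13.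

Step 5. The aryl radical cation may couple oxidatively at its two free ring positions, or tetravalent cerium may attack the electron-rich alkenes. The fallback avoids the dimethyl ether and also makes steps 1, 2 and 4 unnecessary. It sets out from 1 and 5. The sodium phenoxide of 1 (NaH, toluene) should be C-allylated by 5 at its only free ortho position to give 4-methoxy-2-methyl-6-[(2E,6E,10E)-3,7,11,15-tetramethylhexadeca-2,6,10,14-tetraen-1-yl]phenol F5. The para-methoxyphenol is then oxidised under milder conditions with PhI(OAc)2 in MeCN/H2O at 0 °C, with loss of methanol, to rejoin the route at 9.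

**Further compounds**
F1 | step 7 | racemic 2,8-dimethyl-2-[(3E,7E)-4,8,12-trimethyltrideca-3,7,11-trien-1-yl]-2H-chromen-6-ol | CC(C)=CCC/C(C)=C/CC/C(C)=C/CCC1(C)C=Cc2cc(O)cc(C)c2O1
F2 | step 7 | racemic δ-tocotrienol | CC(C)=CCC/C(C)=C/CC/C(C)=C/CCC1(C)CCc2cc(O)cc(C)c2O1
F3 | step 7 | (S)-δ-tocotrienol | CC(C)=CCC/C(C)=C/CC/C(C)=C/CC[C@@]1(C)CCc2cc(O)cc(C)c2O1
F4 | step 8 | (2R)-5-bromo-2,8-dimethyl-2-[(3E,7E)-4,8,12-trimethyltrideca-3,7,11-trien-1-yl]-3,4-dihydro-2H-chromen-6-ol | CC(C)=CCC/C(C)=C/CC/C(C)=C/CC[C@]1(C)CCc2c(Br)c(O)cc(C)c2O1
F5 | step 5 | 4-methoxy-2-methyl-6-[(2E,6E,10E)-3,7,11,15-tetramethylhexadeca-2,6,10,14-tetraen-1-yl]phenol | CC(C)=CCC/C(C)=C/CC/C(C)=C/CC/C(C)=C/Cc1cc(OC)cc(C)c1O
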